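The oxirane is opened retrosynthetically at its O–CH2 bond to a bromohydrin, and this is traced to a 2-arylallyl isovalerate. The key step exploits the isovalerate on the CH2 attached to the quaternary oxirane carbon C2: its carbonyl oxygen can reach that benzylic carbon through a five-membered ring, so bromenium transfer to the alkene lets it close a transient 1,3-dioxolan-2-ylium ring, which water then opens. One operation thus forms the C2–O bond, the CH2–Br bond and the only stereocentre, with both esters and the formyl group already in place. The precursor is the deoxy alkene, the bis-isovalerate of 3-hydroxy-4-(3-hydroxyprop-1-en-2-yl)benzaldehyde.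

Key step: step 4

Remarks on the chemistry:
- Descriptors: (S) in bromohydrin 11 and (R) in target 12 denote the same spatial arrangement; ring closure does not touch the stereocentre, and only the CIP ranking of the CH2Br/CH2O arms changes.
- Catalyst: the sense of induction of cinchona dimers on allylic esters is not established; in step 4 the pseudoenantiomer that gives the (S) series is taken.
- No protecting group is used: an acetal on the formyl group would not survive the aqueous acidic bromination, and any late deprotection would endanger the oxirane.

Step 1
Reactants: 1 4-bromo-3-hydroxybenzaldehyde; 2 bis(pinacolato)diboron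
Product: 3 3-hydroxy-4-(4,4,5,5-tetramethyl-1,3,2-dioxaborolan-2-yl)benzaldehyde
Conditions: Pd(dppf)Cl2 (3 mol %), KOAc (3 equiv), 1,4-dioxane, 90 °C
Reagents that add atoms: none
Why: Miyaura borylation (oxidative addition of zerovalent palladium into C–Br, acetate-assisted transmetalation from 2, reductive elimination) should proceed because KOAc is too weak a base to start Suzuki homocoupling and because free phenols and aryl aldehydes are tolerated.

Step 2
Reactants: 3 3-hydroxy-4-(4,4,5,5-tetramethyl-1,3,2-dioxaborolan-2-yl)benzaldehyde; 4 2-bromoprop-2-en-1-ol
Product: 5 3-hydroxy-4-(3-hydroxyprop-1-en-2-yl)benzaldehyde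
Conditions: Pd(dppf)Cl2 (5 mol %), K2CO3 (3 equiv), 1,4-dioxane–H2O 4:1, 70 °C; work-up at pH 5
Reagents that add atoms: none
Why: Suzuki–Miyaura coupling of an aryl pinacol boronate with a vinyl bromide, for which 2-bromoallyl alcohol is an established partner, should give the 2-arylallyl alcohol with the free hydroxyl groups and the aldehyde as spectators.

Step 3
Reactants: 5 3-hydroxy-4-(3-hydroxyprop-1-en-2-yl)benzaldehyde; 6 3-methylbutanoic anhydride (2.5 equiv)
Product: 7 2-[4-formyl-2-(3-methylbutanoyloxy)phenyl]prop-2-en-1-yl 3-methylbutanoate
Conditions: Et3N (3 equiv), DMAP (5 mol %), CH2Cl2, 0 °C to rt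
Reagents that add atoms: none
Why: DMAP-catalysed acyl transfer (Steglich-type acylation) should esterify the phenol and the primary allylic alcohol in one operation, the aldehyde being inert to an anhydride under basic conditions.

Step 4
Reactants: 7 2-[4-formyl-2-(3-methylbutanoyloxy)phenyl]prop-2-en-1-yl 3-methylbutanoate
Product: 11 (2S)-3-bromo-2-[4-formyl-2-(3-methylbutanoyloxy)phenyl]-2-hydroxypropyl 3-methylbutanoate, via bromiranium ion 8 (not isolated), via dioxolan-2-ylium ion 9 (not isolated), via 2-hydroxy-1,3-dioxolane 10 (not isolated)
Conditions: NBS (1.2 equiv), (DHQ)2PHAL or (DHQD)2PHAL (10 mol %, whichever delivers (S)-11), CSA (10 mol %), H2O (5 equiv), acetone, −30 °C, dark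
Reagents that add atoms: N-bromosuccinimide O=C1CCC(=O)N1Br; water O
Why: Proposed new method: the protonated cinchona dimer should hand bromenium from NBS to one face of the 1,1-disubstituted alkene (bromiranium ion 8), the carbonyl oxygen of the allylic isovalerate opens 8 at the benzylic carbon anti to bromine to give dioxolan-2-ylium ion 9, water adds at the acyl carbon (10), and the hemiorthoester collapses to primary ester and tertiary alcohol 11, a tertiary-ester isomer (by 1,2-acyl shift) or direct capture of 8 by water leading to the same compound. The closest known reaction types are the cinchona-dimer-catalysed halocyclisation of N-(2-arylallyl) amides to 5-aryl-5-(halomethyl)oxazolines and Woodward–Prévost acyloxonium capture by water; an ester carbonyl as internal nucleophile under this catalysis is the untested element. Two transient rings close, the three-membered bromiranium by bromenium addition across the alkene and the 1,3-dioxolan-2-ylium by 5-exo attack on the internal alkene carbon (5-exo-tet opening of 8), and neither remains in 11. The one new stereocentre (benzylic carbinol carbon, S) is set by catalyst control of the alkene face that receives bromine and is relayed by the stereospecific anti opening. The step needs Markovnikov regiochemistry, secured by the aryl group and the five-membered ring size, and chemoselectivity for the alkyl ester carbonyl (more Lewis basic, five-membered closure) over the aryl ester carbonyl (six-membered closure) and for the alkene over the formyl group, secured by low temperature, darkness and the small excess of water. The para-formyl group disfavours an open benzylic cation, which should protect the enantiomeric purity at the cost of rate.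

Step 5
Reactants: 11 (2S)-3-bromo-2-[4-formyl-2-(3-methylbutanoyloxy)phenyl]-2-hydroxypropyl 3-methylbutanoate
Product: 12 [(2R)-2-[4-formyl-2-(3-methylbutanoyloxy)phenyl]oxiran-2-yl]methyl 3-methylbutanoate
Conditions: Ag2O (1.5 equiv), 4 Å MS, CH2Cl2, rt, dark
Reagents that add atoms: none
Why: Silver-assisted intramolecular Williamson etherification (3-exo-tet) should close the oxirane because Ag2O serves as halophile and mild base, so that the tertiary hydroxyl displaces the activated primary bromide without a free alkoxide that could take the acyl group from the aryl ester, no bond at the stereocentre is broken, and the sieves keep the medium dry so that the formyl group is not oxidised.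

Compound list
1 | 4-bromo-3-hydroxybenzaldehyde | O=Cc1ccc(Br)c(O)c1 | starting material
2 | bis(pinacolato)diboron | CC1(C)OB(OC1(C)C)B1OC(C)(C)C(C)(C)O1 | starting material
3 | 3-hydroxy-4-(4,4,5,5-tetramethyl-1,3,2-dioxaborolan-2-yl)benzaldehyde | O=Cc1ccc(B2OC(C)(C)C(C)(C)O2)c(O)c1 | intermediate
4 | 2-bromoprop-2-en-1-ol | OCC(Br)=C | starting material
5 | 3-hydroxy-4-(3-hydroxyprop-1-en-2-yl)benzaldehyde | C=C(CO)c1ccc(C=O)cc1O | intermediate
6 | 3-methylbutanoic anhydride (isovaleric anhydride) | CC(C)CC(=O)OC(=O)CC(C)C | starting material
7 | 2-[4-formyl-2-(3-methylbutanoyloxy)phenyl]prop-2-en-1-yl 3-methylbutanoate | C=C(COC(=O)CC(C)C)c1ccc(C=O)cc1OC(=O)CC(C)C | intermediate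
8 | (2R)-2-[4-formyl-2-(3-methylbutanoyloxy)phenyl]-2-[(3-methylbutanoyloxy)methyl]bromiranium ion | CC(C)CC(=O)OC[C@]1(c2ccc(C=O)cc2OC(=O)CC(C)C)C[Br+]1 | intermediate
9 | (4S)-4-(bromomethyl)-4-[4-formyl-2-(3-methylbutanoyloxy)phenyl]-2-(2-methylpropyl)-1,3-dioxolan-2-ylium ion | CC(C)CC1=[O+][C@@](CBr)(c2ccc(C=O)cc2OC(=O)CC(C)C)CO1 | intermediate
10 | 2-[(4S)-4-(bromomethyl)-2-hydroxy-2-(2-methylpropyl)-1,3-dioxolan-4-yl]-5-formylphenyl 3-methylbutanoate (both epimers at the orthoester carbon) | CC(C)CC1(O)O[C@@](CBr)(c2ccc(C=O)cc2OC(=O)CC(C)C)CO1 | intermediate
11 | (2S)-3-bromo-2-[4-formyl-2-(3-methylbutanoyloxy)phenyl]-2-hydroxypropyl 3-methylbutanoate | CC(C)CC(=O)OC[C@@](O)(c1ccc(C=O)cc1OC(=O)CC(C)C)CBr | intermediate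
12 | [(2R)-2-[4-formyl-2-(3-methylbutanoyloxy)phenyl]oxiran-2-yl]methyl 3-methylbutanoate | CC(C)CC(=O)OC[C@@]1(c2ccc(C=O)cc2OC(=O)CC(C)C)CO1 | target

Total step count: 5
Longest linear sequence: 5 steps (1 → 3 → 5 → 7 → 11 → 12)

Steps most likely to fail

Step 4 (key step). What may go wrong: poor facial selectivity in bromenium delivery, or an uncatalysed racemic bromination outpacing the catalysed path on this deactivated alkene. The fallback uses known chemistry, a Katsuki–Sharpless asymmetric epoxidation of a 2-arylallyl alcohol, and leaves the route at 5 and rejoins it at 12. Phenol-selective acylation of 5 with 6 (1.05 equiv, K2CO3, MeCN, 0 °C; the phenoxide reacts, the neutral primary alcohol does not without DMAP) should give 5-formyl-2-(3-hydroxyprop-1-en-2-yl)phenyl 3-methylbutanoate F1. Epoxidation of F1 with Ti(OiPr)4, L-(+)-diethyl tartrate, tert-butyl hydroperoxide and 4 Å MS in CH2Cl2 at −20 °C should give 5-formyl-2-[(2S)-2-(hydroxymethyl)oxiran-2-yl]phenyl 3-methylbutanoate F2. The tartrate fixes the face as in the 2-substituted glycidol series. Acylation of F2 with 6 (Et3N, DMAP, CH2Cl2, 0 °C) should give 12, the descriptor changing from S to R by CIP ranking only. This fallback also makes step 5 unnecessary.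

Step 5. What may go wrong: slow silver-assisted ionisation of the neopentyl-type C–Br bond, leaving time for oxidation of the formyl group by Ag2O or for acyl transfer from the aryl ester to the tertiary oxygen. The fallback sets out from 11 and returns at 12, and generates the nucleophile by fluoride instead of activating the leaving group with silver. Silylation of the tertiary hydroxyl (TMSCl, imidazole, DMF, 0 °C) should give (2S)-3-bromo-2-[4-formyl-2-(3-methylbutanoyloxy)phenyl]-2-(trimethylsilyloxy)propyl 3-methylbutanoate F3. One equivalent of Bu4NF in THF at −78 °C, warming to −20 °C, then unmasks the alkoxide in homogeneous solution without silver or amide base. The alkoxide should close onto the CH2Br carbon by the same 3-exo-tet displacement, a known fluoride-triggered epoxide formation from β-halo silyl ethers.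

Step 1. What may go wrong: protodeborylation, reductive debromination or catalyst inhibition by the free ortho-phenol, so that boronate 3 is not obtained cleanly; the same weakness would carry into step 2. The fallback reverses the polarity by a Stille coupling, going from 1 straight to 5 and replacing steps 1 and 2. 2-(Tributylstannyl)prop-2-en-1-ol F4 is made by α-selective hydrostannation of prop-2-yn-1-ol with Bu3SnH (Mo(CO)3(CNtBu)3 catalyst, THF, 55 °C). Coupling of F4 with 1 (Pd(PPh3)4, CuI, DMF, 80 °C) should give 5 without any arylboron species.

Further compounds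
F1 | step 4 | 5-formyl-2-(3-hydroxyprop-1-en-2-yl)phenyl 3-methylbutanoate | C=C(CO)c1ccc(C=O)cc1OC(=O)CC(C)C
F2 | step 4 | 5-formyl-2-[(2S)-2-(hydroxymethyl)oxiran-2-yl]phenyl 3-methylbutanoate | OC[C@@]1(c2ccc(C=O)cc2OC(=O)CC(C)C)CO1
F3 | step 5 | (2S)-3-bromo-2-[4-formyl-2-(3-methylbutanoyloxy)phenyl]-2-(trimethylsilyloxy)propyl 3-methylbutanoate | CC(C)CC(=O)OC[C@@](O[Si](C)(C)C)(c1ccc(C=O)cc1OC(=O)CC(C)C)CBr
F4 | step 1 | 2-(tributylstannyl)prop-2-en-1-ol | OCC(=C)[Sn](CCCC)(CCCC)CCCC
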